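The B ring is cut out of the flavone altogether: its C5'–C6', C1'–C2' and C2'–C3' bonds are made in one Dötz benzannulation between 2-ethynyl-5,6,7-trimethoxychromone (the complete A/C bicycle) and a methoxy(alkenyl)carbene chromium complex whose alkene carries the future 4'-OMe and a benzyl-protected 3'-oxygen. The step exploits the B-ring pattern itself: the para-related oxygens at C2' and C5' are the CO-derived phenol and the carbene methoxy, and the lone hydrogen at C6' is the alkyne terminus. It leaves 2'-OH free and 3'-O benzylated, so methylation followed by one BCl3 treatment (3'-OBn and chelated 5-OMe) finishes psiadiarabicin.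

Key step: step 8

Remark on stereochemistry: the target has no stereocentre and is achiral, so no enantiocontrol is needed; the only stereo-element on the route, the enol ether geometry of 8–14, disappears in step 8.
Remark on materials: acetophenone 1 is assumed to be a purchasable building block.

Step 1
Reactants: 1 1-(6-hydroxy-2,3,4-trimethoxyphenyl)ethan-1-one
Product: 3 5,6,7-trimethoxy-2-methyl-4H-chromen-4-one, via β-diketone 2 (not isolated)
Conditions: NaH, EtOAc, THF, reflux; then AcOH, H2SO4 (cat.), 90 °C
Reagents that add atoms: ethyl acetate, CCOC(C)=O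
Why: Claisen condensation of the ketone enolate with ethyl acetate followed by acid-catalysed cyclodehydration of the o-hydroxyaryl 1,3-diketone is the standard 2-methylchromone synthesis and should tolerate the three aryl methyl ethers.

Step 2
Reactants: 3 5,6,7-trimethoxy-2-methyl-4H-chromen-4-one
Product: 4 5,6,7-trimethoxy-4-oxo-4H-chromene-2-carbaldehyde
Conditions: SeO2, 1,4-dioxane, reflux
Reagents that add atoms: selenium dioxide, O=[Se]=O
Why: Riley oxidation of the 2-methyl group, which is vinylogously activated by the pyrone carbonyl, is the established route from 2-methylchromones to chromone-2-carbaldehydes and leaves methoxyarenes alone.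

Step 3
Reactants: 4 5,6,7-trimethoxy-4-oxo-4H-chromene-2-carbaldehyde
Product: 5 2-ethynyl-5,6,7-trimethoxy-4H-chromen-4-one
Conditions: MeC(O)C(N2)P(O)(OMe)2, NaOMe (1 equiv), THF, −78 °C; then 4, −78 °C → rt
Reagents that add atoms: dimethyl (1-diazo-2-oxopropyl)phosphonate, CC(=O)C(=[N+]=[N-])P(=O)(OC)OC
Why: Seyferth–Gilbert homologation with the Ohira–Bestmann reagent, in which the diazophosphonate anion is released at low temperature in THF so that the non-enolisable aldehyde is olefinated and the diazoalkene loses N2 with 1,2-hydride shift while the nucleophile-sensitive pyrone C2 and the product enynone never see a methanolic base.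

Step 4
Reactants: 6 methyl methoxyacetate
Product: 8 methyl (Z)-3-(benzyloxy)-2-methoxyprop-2-enoate, via sodium formyl enolate 7 (not isolated)
Conditions: NaH, HCO2Me, THF, 0 °C → rt; then BnBr, DMF, rt
Reagents that add atoms: methyl formate, COC=O; benzyl bromide, BrCc1ccccc1
Why: Crossed Claisen formylation gives the stabilised sodium enolate, whose alkylation in DMF should go to oxygen because C-alkylation would build a quaternary centre, and the enol ether is expected mainly as the (Z)-isomer with benzyloxy anti to the ester and syn to the 2-methoxy group.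

Step 5
Reactants: 8 methyl (Z)-3-(benzyloxy)-2-methoxyprop-2-enoate
Product: 9 (Z)-3-(benzyloxy)-2-methoxyprop-2-enoic acid
Conditions: LiOH, THF–H2O, rt; then aq. HCl to pH 3, 0 °C
Reagents that add atoms: water (as hydroxide), O
Why: Ester saponification of a 3-alkoxyacrylate, a routine operation in which the vinylogous carbonate survives hydroxide at room temperature and a brief cold acidification.

Step 6
Reactants: 9 (Z)-3-(benzyloxy)-2-methoxyprop-2-enoic acid
Product: 10 (Z)-3-(benzyloxy)-2-methoxyprop-2-enoyl chloride
Conditions: (COCl)2, DMF (cat.), CH2Cl2, 0 °C → rt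
Reagents that add atoms: oxalyl chloride, O=C(Cl)C(Cl)=O
Why: Vilsmeier-catalysed acid chloride formation, the usual way to 3-alkoxyacryloyl chlorides, with no α-hydrogen that could open a ketene pathway.

Step 7
Reactants: 10 (Z)-3-(benzyloxy)-2-methoxyprop-2-enoyl chloride; 11 chromium hexacarbonyl
Product: 14 pentacarbonyl[(Z)-3-(benzyloxy)-1,2-dimethoxyprop-2-en-1-ylidene]chromium, via disodium pentacarbonylchromate 12 (not isolated), via sodium acylchromate 13 (not isolated)
Conditions: 11, NaC10H8, THF, −78 °C; then 10, −78 → 0 °C; then Me3OBF4, CH2Cl2, 0 °C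
Reagents that add atoms: trimethyloxonium tetrafluoroborate, C[O+](C)C.F[B-](F)(F)F
Why: Acyl chloride route to Fischer carbenes, in which the pentacarbonylchromate dianion is acylated at the most electrophilic carbon and the acylchromate is O-methylated by the Meerwein salt, which avoids a 1,2-dialkoxyvinyllithium that could not be generated regioselectively.

Step 8
Reactants: 5 2-ethynyl-5,6,7-trimethoxy-4H-chromen-4-one; 14 pentacarbonyl[(Z)-3-(benzyloxy)-1,2-dimethoxyprop-2-en-1-ylidene]chromium
Product: 16 2-[3-(benzyloxy)-2-hydroxy-4,5-dimethoxyphenyl]-5,6,7-trimethoxy-4H-chromen-4-one, via tricarbonylchromium phenol complex 15 (not isolated)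
Conditions: 14 (1.3 equiv), THF, 50 °C, Ar; then air, MeCN, rt
Reagents that add atoms: none
Why: Proposed new method: thermal CO loss from 14 should let the alkyne insert into the Cr=C bond to give a vinylcarbene, CO insertion then gives a chromium-bound dienylketene, and 6π-electrocyclisation of that ketene onto the benzyloxy-bearing alkene carbon followed by enolisation closes the six-membered B ring as the Cr(CO)3-complexed 4-methoxyphenol 15, which air should release without taking it on to the quinone. The closest known reaction type is the Dötz benzannulation of alkenyl(alkoxy)carbene chromium complexes with terminal alkynes, including alkenyl units that carry an α-oxygen; what is untested is the additional β-oxygen on the alkenyl unit and a 2-ethynylchromone as the alkyne. The closure is electrocyclic, with the carbene carbon becoming C5', the alkyne carbons C6' and C1', the inserted CO C2' and the alkene carbons C4' and C3'; no stereocentre is formed and the alkene geometry of 14 is lost on aromatisation. The regiochemistry needed, chromonyl carbon next to the new C–OH, should follow from the large steric difference between H and the chromonyl group at a terminal alkyne. The chemoselectivity needed, CO insertion ahead of cyclopentannulation or interception of the vinylcarbene by the pyrone, is what methoxy carbenes of chromium with an alkenyl partner normally give, and the (Z)-geometry keeps the benzyloxy group away from chromium so that it neither chelates the metal nor crowds the ring-closing terminus.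

Step 9
Reactants: 16 2-[3-(benzyloxy)-2-hydroxy-4,5-dimethoxyphenyl]-5,6,7-trimethoxy-4H-chromen-4-one
Product: 17 2-[3-(benzyloxy)-2,4,5-trimethoxyphenyl]-5,6,7-trimethoxy-4H-chromen-4-one
Conditions: MeI, K2CO3, acetone, reflux
Reagents that add atoms: iodomethane, CI
Why: Williamson O-methylation of the only free hydroxyl in the molecule, so no selectivity question arises.

Step 10
Reactants: 17 2-[3-(benzyloxy)-2,4,5-trimethoxyphenyl]-5,6,7-trimethoxy-4H-chromen-4-one
Product: 18 psiadiarabicin [5-hydroxy-2-(3-hydroxy-2,4,5-trimethoxyphenyl)-6,7-dimethoxy-4H-chromen-4-one]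
Conditions: BCl3, C6HMe5, CH2Cl2, −78 → 0 °C; then H2O
Reagents that add atoms: none
Why: Lewis-acid ether cleavage in which BCl3 removes the aryl benzyl ether at low temperature (benzyl cation trapped by pentamethylbenzene) and, on warming, the 5-methoxy group through the six-membered boron chelate with the C4 carbonyl, while the non-chelated methyl ethers should stay.

Compound list
1 | 1-(6-hydroxy-2,3,4-trimethoxyphenyl)ethan-1-one | CC(=O)c1c(O)cc(OC)c(OC)c1OC | starting material
2 | 1-(6-hydroxy-2,3,4-trimethoxyphenyl)butane-1,3-dione (formed as its sodium enolate) | CC(=O)CC(=O)c1c(O)cc(OC)c(OC)c1OC | intermediate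
3 | 5,6,7-trimethoxy-2-methyl-4H-chromen-4-one | Cc1cc(=O)c2c(OC)c(OC)c(OC)cc2o1 | intermediate
4 | 5,6,7-trimethoxy-4-oxo-4H-chromene-2-carbaldehyde | O=Cc1cc(=O)c2c(OC)c(OC)c(OC)cc2o1 | intermediate
5 | 2-ethynyl-5,6,7-trimethoxy-4H-chromen-4-one | C#Cc1cc(=O)c2c(OC)c(OC)c(OC)cc2o1 | intermediate
6 | methyl methoxyacetate | COCC(=O)OC | starting material
7 | sodium 2,3-dimethoxy-3-oxoprop-1-en-1-olate (delocalised enolate of methyl 2-formyl-2-methoxyacetate, C=C geometry not defined) | [Na+].COC(=O)C(OC)=C[O-] | intermediate
8 | methyl (Z)-3-(benzyloxy)-2-methoxyprop-2-enoate | COC(=O)/C(OC)=C/OCc1ccccc1 | intermediate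
9 | (Z)-3-(benzyloxy)-2-methoxyprop-2-enoic acid | OC(=O)/C(OC)=C/OCc1ccccc1 | intermediate
10 | (Z)-3-(benzyloxy)-2-methoxyprop-2-enoyl chloride | ClC(=O)/C(OC)=C/OCc1ccccc1 | intermediate
11 | chromium hexacarbonyl | O=C=[Cr](=C=O)(=C=O)(=C=O)(=C=O)=C=O | starting material
12 | disodium pentacarbonylchromate(2−) | [Na+].[Na+].O=C=[Cr-2](=C=O)(=C=O)(=C=O)=C=O | intermediate
13 | sodium pentacarbonyl[(Z)-3-(benzyloxy)-2-methoxy-1-oxidoprop-2-en-1-ylidene]chromate(1−) | [Na+].[O-]C(/C(OC)=C/OCc1ccccc1)=[Cr](=C=O)(=C=O)(=C=O)(=C=O)=C=O | intermediate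
14 | pentacarbonyl[(Z)-3-(benzyloxy)-1,2-dimethoxyprop-2-en-1-ylidene]chromium | COC(/C(OC)=C/OCc1ccccc1)=[Cr](=C=O)(=C=O)(=C=O)(=C=O)=C=O | intermediate
15 | tricarbonyl{η6-2-[3-(benzyloxy)-2-hydroxy-4,5-dimethoxyphenyl]-5,6,7-trimethoxy-4H-chromen-4-one}chromium, B ring bound to chromium (SMILES written as arene plus Cr(CO)3 fragment because the η6 bond cannot be expressed) | COc1cc(-c2cc(=O)c3c(OC)c(OC)c(OC)cc3o2)c(O)c(OCc2ccccc2)c1OC.O=C=[Cr](=C=O)=C=O | intermediate
16 | 2-[3-(benzyloxy)-2-hydroxy-4,5-dimethoxyphenyl]-5,6,7-trimethoxy-4H-chromen-4-one | COc1cc(-c2cc(=O)c3c(OC)c(OC)c(OC)cc3o2)c(O)c(OCc2ccccc2)c1OC | intermediate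
17 | 2-[3-(benzyloxy)-2,4,5-trimethoxyphenyl]-5,6,7-trimethoxy-4H-chromen-4-one | COc1cc(-c2cc(=O)c3c(OC)c(OC)c(OC)cc3o2)c(OC)c(OCc2ccccc2)c1OC | intermediate
18 | psiadiarabicin, 5-hydroxy-2-(3-hydroxy-2,4,5-trimethoxyphenyl)-6,7-dimethoxy-4H-chromen-4-one | COc1cc(-c2cc(=O)c3c(O)c(OC)c(OC)cc3o2)c(OC)c(O)c1OC | target

Total step count: 10
Longest linear sequence: 7 steps (6 → 8 → 9 → 10 → 14 → 16 → 17 → 18); the alkyne branch from 1 is 6 steps to the target.

Steps most likely to fail

Step 8 (Proposed new method). The donor-stabilised, doubly oxygenated carbene may lose CO or insert the electron-poor enynone alkyne too slowly. CO insertion may also lose to cyclopentannulation or to capture of the vinylcarbene by the pyrone, or the electron-rich phenol may be oxidised during decomplexation. The fallback uses only known flavone chemistry, sets out from acetophenone 1 and comes back at 17. 2,6-Dimethoxyphenol is benzylated (BnBr, K2CO3, DMF) to 2-(benzyloxy)-1,3-dimethoxybenzene F1. Vilsmeier–Haack formylation (POCl3, DMF) para to a methoxy group should give 3-(benzyloxy)-2,4-dimethoxybenzaldehyde F2. Bromination (NBS, MeCN) at the position para to the 2-methoxy group should give 3-(benzyloxy)-5-bromo-2,4-dimethoxybenzaldehyde F3. Copper-catalysed Ullmann-type methoxylation (NaOMe, CuBr, MeOH–DMF) should give 3-(benzyloxy)-2,4,5-trimethoxybenzaldehyde F4. Claisen–Schmidt condensation of F4 with 1 (KOH, EtOH) should give (E)-3-[3-(benzyloxy)-2,4,5-trimethoxyphenyl]-1-(6-hydroxy-2,3,4-trimethoxyphenyl)prop-2-en-1-one F5. Oxidative cyclisation of this 2'-hydroxychalcone (I2 cat., DMSO, 120 °C) should give 17, after which step 10 is unchanged.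

Step 3. The diazophosphonate anion or residual methoxide may attack the pyrone at C2 and open the ring, or add in conjugate fashion to the newly formed enynone. The fallback sets out from aldehyde 4 and comes back at alkyne 5, replacing the basic homologation by olefination and a fluoride-induced elimination. Dibromo-olefination (CBr4, PPh3, CH2Cl2, 0 °C) should give 2-(2,2-dibromoethenyl)-5,6,7-trimethoxy-4H-chromen-4-one F6. Palladium-catalysed selective hydrogenolysis of the trans bromine (Bu3SnH, Pd(PPh3)4, toluene) should give 2-[(Z)-2-bromoethenyl]-5,6,7-trimethoxy-4H-chromen-4-one F7. Anti-elimination with TBAF in DMF at room temperature should then deliver 5.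

Step 10. Once the boron chelate has formed at O5 and the 3'-oxygen is borylated, dealkylation may run on to the 6-methoxy group or to the methoxy groups flanking C3'. Alternatively the chelated ether may not cleave at a temperature that spares the others. The fallback sets out from 17 and comes back at 18, separating the two deprotections by mechanism. Hydrogenolysis (H2, Pd/C, EtOAc–THF) should give 2-(3-hydroxy-2,4,5-trimethoxyphenyl)-5,6,7-trimethoxy-4H-chromen-4-one F8. Brønsted-acid 5-O-demethylation (conc. HCl, EtOH, reflux), which acts only on the methoxy group peri to the protonated carbonyl, should then give 18.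

Step 7 is air- and moisture-sensitive but follows an established acylation and alkylation sequence and is ranked below these three.

Further compounds
F1 | step 8 | 2-(benzyloxy)-1,3-dimethoxybenzene | COc1cccc(OC)c1OCc1ccccc1
F2 | step 8 | 3-(benzyloxy)-2,4-dimethoxybenzaldehyde | COc1ccc(C=O)c(OC)c1OCc1ccccc1
F3 | step 8 | 3-(benzyloxy)-5-bromo-2,4-dimethoxybenzaldehyde | COc1c(Br)cc(C=O)c(OC)c1OCc1ccccc1
F4 | step 8 | 3-(benzyloxy)-2,4,5-trimethoxybenzaldehyde | COc1cc(C=O)c(OC)c(OCc2ccccc2)c1OC
F5 | step 8 | (E)-3-[3-(benzyloxy)-2,4,5-trimethoxyphenyl]-1-(6-hydroxy-2,3,4-trimethoxyphenyl)prop-2-en-1-one | COc1cc(/C=C/C(=O)c2c(O)cc(OC)c(OC)c2OC)c(OC)c(OCc2ccccc2)c1OC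
F6 | step 3 | 2-(2,2-dibromoethenyl)-5,6,7-trimethoxy-4H-chromen-4-one | BrC(Br)=Cc1cc(=O)c2c(OC)c(OC)c(OC)cc2o1
F7 | step 3 | 2-[(Z)-2-bromoethenyl]-5,6,7-trimethoxy-4H-chromen-4-one | Br/C=C\c1cc(=O)c2c(OC)c(OC)c(OC)cc2o1
F8 | step 10 | 2-(3-hydroxy-2,4,5-trimethoxyphenyl)-5,6,7-trimethoxy-4H-chromen-4-one | COc1cc(-c2cc(=O)c3c(OC)c(OC)c(OC)cc3o2)c(OC)c(O)c1OC
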